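**Retrosynthetic overview**
1. The target, cis-(4S,5S)-4-hydroxy-2-methyl-5-geranylgeranylcyclohex-2-enone, comes from mild hydrolysis of the corresponding cis allylic alcohol dimethyl ketal.
2. That alcohol comes from a dynamic kinetic asymmetric transfer hydrogenation of a racemic α'-geranylgeranyl enone ketal, which sets both stereocentres in one step (the ketoreductase-like step).
3. The enone ketal comes from regioselective copper hydride 1,4-reduction of a prenylated quinone monoketal (the ene-reductase-like step), itself made by PhI(OAc)2/MeOH oxidation of a prenylated p-methoxyphenol (quinol to quinone level).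
4. The prenylated phenol comes from ortho-C-geranylgeranylation of 4-methoxy-3-methylphenol with all-E-geranylgeraniol (aromatic prenyl transfer).
5. Ring order: no ring is built. The single six-membered ring enters as the arene (as the toluquinol unit does in nature), is dearomatised in step 2 and reduced in steps 3 and 4.

Assumption: 4-methoxy-3-methylphenol and all-E-geranylgeraniol are bought as such; the absolute sense of step 4 follows the usual (S,S)-TsDPEN model and is to be confirmed by Mosher ester analysis on the first run, with the (R,R)-catalyst used if it proves opposite.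

**Step 1**
Reactants: 1 4-methoxy-3-methylphenol; 2 (2E,6E,10E)-geranylgeraniol
Product: 3 2-[(2E,6E,10E)-3,7,11,15-tetramethylhexadeca-2,6,10,14-tetraen-1-yl]-4-methoxy-5-methylphenol
Conditions: acidic Al2O3 (about 2 g per mmol of 2), 1 (2 equiv, excess recovered), ClCH2CH2Cl, 80 °C, 24 h
Reagents that add atoms: none
Why: Alumina-promoted ortho-selective Friedel–Crafts allylation of a phenol with an allylic alcohol (the laboratory counterpart of aromatic prenyl transfer): the surface-bound phenol is alkylated only ortho to OH, at the open C6 rather than at C2 (wedged between OH and CH3), the linear 2E allyl terminus is retained and no stereocentre is formed.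

**Step 2**
Reactants: 3 2-geranylgeranyl-4-methoxy-5-methylphenol
Product: 4 2-[(2E,6E,10E)-3,7,11,15-tetramethylhexadeca-2,6,10,14-tetraen-1-yl]-4,4-dimethoxy-5-methylcyclohexa-2,5-dien-1-one
Conditions: PhI(OAc)2 (1.1 equiv), MeOH, 0 °C, 20 min; aq. NaHCO3 quench; chromatography on Et3N-deactivated silica
Reagents that add atoms: methanol, CO
Why: Hypervalent-iodine oxidative dearomatisation of a p-methoxyphenol in methanol (quinone monoketal formation): the phenoxenium ion is captured by MeOH at the methoxy-bearing para carbon far faster than PhI(OAc)2 touches isolated trisubstituted alkenes, which fixes the ketone next to the side chain and the ketal next to the methyl group.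

**Step 3**
Reactants: 4 2-geranylgeranyl-4,4-dimethoxy-5-methylcyclohexa-2,5-dien-1-one
Product: 5 rac-6-[(2E,6E,10E)-3,7,11,15-tetramethylhexadeca-2,6,10,14-tetraen-1-yl]-4,4-dimethoxy-3-methylcyclohex-2-en-1-one
Conditions: Cu(OAc)2·H2O (5 mol %), 1,2-bis(diphenylphosphino)benzene (5 mol %), PhMe2SiH (1.5 equiv), t-BuOH (1.5 equiv), toluene, 0 °C
Reagents that add atoms: none
Why: Stryker-type copper hydride 1,4-reduction: hydride goes only to the unsubstituted β-carbon C3 of the cross-conjugated dienone (the other β-carbon carries CH3 and is fully substituted), isolated alkenes and the ketal are inert to CuH, and t-BuOH protonates the copper enolate to give the epimerisable α'-stereocentre as a racemate.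

**Step 4**
Reactants: 5 rac-6-geranylgeranyl-4,4-dimethoxy-3-methylcyclohex-2-en-1-one
Product: 7 (4S,5S)-4-hydroxy-2-methyl-5-[(2E,6E,10E)-3,7,11,15-tetramethylhexadeca-2,6,10,14-tetraen-1-yl]cyclohex-2-en-1-one (target), via ketal alcohol 6 (not isolated)
Conditions: RuCl[(S,S)-TsDPEN](p-cymene) (2 mol %), t-BuOK (0.3 equiv), i-PrOH (0.05 M), 25 °C; then THF, 5% aq. oxalic acid, 0 °C → rt
Reagents that add atoms: water, O
Why: Proposed new method: a Noyori–Ikariya asymmetric transfer hydrogenation run as a base-mediated dynamic kinetic resolution, in which the alkoxide racemises C6 of 5 through the cross-conjugated dienolate faster than the mismatched enantiomer is reduced, while the (S,S)-ruthenium hydride (alkenyl CH–π contact with the cymene ligand fixing the carbonyl face, giving 1S) reduces the matched enantiomer 1,2 from the less hindered equatorial direction of the half-chair so that OH and the pseudo-equatorial side chain end up cis (1S,6S); the closest known reactions are the Ru-TsDPEN transfer hydrogenation of 4,4-dialkoxycyclohex-2-enones to allylic alcohols and the base-mediated dynamic kinetic hydrogenation of 2-alkylcyclohexanones to cis-alcohols, and the aqueous oxalic acid then performs an ordinary acetal hydrolysis that cannot scramble C4 or C5 because neither is α to the new ketone.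

**Compound list**
1 | 4-methoxy-3-methylphenol | COc1ccc(O)cc1C | starting material
2 | (2E,6E,10E)-geranylgeraniol | CC(C)=CCC/C(C)=C/CC/C(C)=C/CC/C(C)=C/CO | starting material
3 | 2-[(2E,6E,10E)-geranylgeranyl]-4-methoxy-5-methylphenol | CC(C)=CCC/C(C)=C/CC/C(C)=C/CC/C(C)=C/Cc1cc(OC)c(C)cc1O | intermediate
4 | 2-[(2E,6E,10E)-geranylgeranyl]-4,4-dimethoxy-5-methylcyclohexa-2,5-dien-1-one (quinone monoketal) | CC(C)=CCC/C(C)=C/CC/C(C)=C/CC/C(C)=C/CC1=CC(OC)(OC)C(C)=CC1=O | intermediate
5 | rac-6-[(2E,6E,10E)-geranylgeranyl]-4,4-dimethoxy-3-methylcyclohex-2-en-1-one (racemic at C6) | CC(C)=CCC/C(C)=C/CC/C(C)=C/CC/C(C)=C/CC1CC(OC)(OC)C(C)=CC1=O | intermediate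
6 | (1S,6S)-6-[(2E,6E,10E)-geranylgeranyl]-4,4-dimethoxy-3-methylcyclohex-2-en-1-ol (cis; formed and hydrolysed in the flask) | CC(C)=CCC/C(C)=C/CC/C(C)=C/CC/C(C)=C/C[C@H]1CC(OC)(OC)C(C)=C[C@H]1O | intermediate
7 | (4S,5S)-4-hydroxy-2-methyl-5-[(2E,6E,10E)-geranylgeranyl]cyclohex-2-en-1-one (cis) | CC(C)=CCC/C(C)=C/CC/C(C)=C/CC/C(C)=C/C[C@H]1CC(=O)C(C)=C[C@H]1O | target

**Totals**
Total step count: 4. Longest linear sequence: 4 steps (1 or 2 → 3 → 4 → 5 → 7).

**Steps most likely to fail, with fallbacks**

Step 4 (highest risk). The α'-centre may epimerise too slowly, or the catalyst may not override the α'-substituent, giving low ee or cis/trans mixtures. The fallback sets out from 5 and comes back at 6. It replaces the catalytic dynamic resolution by a diastereoselective reduction followed by an enzymatic kinetic resolution. Compound 5 is reduced with LiBH(s-Bu)3 in THF at −78 °C (1,2-attack from the equatorial direction on the β,β-disubstituted enone), giving the cis alcohol as a racemate of 6 and its mirror image, the (1R,6R)-alcohol F1. Burkholderia cepacia lipase (Amano PS) with vinyl acetate in t-BuOMe at 30 °C is predicted by the Kazlauskas rule (C6 as the large group) to acetylate only the (1S,6S) enantiomer, giving the (1S,6S)-acetate F2 and leaving F1. After chromatographic separation, K2CO3 in MeOH at 0 °C converts F2 into 6, which is hydrolysed with aqueous oxalic acid exactly as in the second half of step 4. F1 can be returned to 5 by MnO2 oxidation and base epimerisation.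

Step 1. Ortho-regioselectivity on alumina (C6 against C2), chroman formation or cation–olefin cyclisation of the C20 chain could depress the yield. The fallback sets out from 1 and 2 and comes back at 3. It replaces the acid-surface Friedel–Crafts reaction by base-mediated ortho-C-alkylation of a phenoxide ion pair. Compound 2 is converted with PBr3 in Et2O at −10 °C into geranylgeranyl bromide F3. Compound 1 is deprotonated with NaH in toluene to sodium 4-methoxy-3-methylphenolate F4. The suspension of F4 is treated with F3 at 0 °C → rt. In the non-polar medium the tight ion pair is alkylated at the free ortho carbon by direct displacement with the E geometry intact, giving 3 after the O-alkyl ether by-product is removed.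

Step 3. Over-reduction, 1,2-reduction, or reductive re-aromatisation of the quinone monoketal could compete with the clean 1,4-reduction. The fallback sets out from 1 and comes back at 5. It moves the side-chain attachment from the arene to an enolate, a reductive alkylation that bypasses 3 and 4. Compound 1 is oxidised with PhI(OAc)2 in MeOH at 0 °C to 4,4-dimethoxy-3-methylcyclohexa-2,5-dien-1-one F5. LiBH(s-Bu)3 in THF at −78 °C adds hydride to the unsubstituted β-carbon of F5 (not the methyl-bearing one) to give the lithium dienolate F6. In the same flask F6 is alkylated at the α'-carbon with geranylgeranyl bromide F3 (made from 2 with PBr3 as above; DMPU, −78 → 0 °C) to give 5.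

**Further compounds**
F1 | step 4 | (1R,6R)-6-[(2E,6E,10E)-geranylgeranyl]-4,4-dimethoxy-3-methylcyclohex-2-en-1-ol | CC(C)=CCC/C(C)=C/CC/C(C)=C/CC/C(C)=C/C[C@@H]1CC(OC)(OC)C(C)=C[C@@H]1O
F2 | step 4 | (1S,6S)-6-[(2E,6E,10E)-geranylgeranyl]-4,4-dimethoxy-3-methylcyclohex-2-en-1-yl acetate | CC(C)=CCC/C(C)=C/CC/C(C)=C/CC/C(C)=C/C[C@H]1CC(OC)(OC)C(C)=C[C@H]1OC(C)=O
F3 | step 1 | (2E,6E,10E)-geranylgeranyl bromide | CC(C)=CCC/C(C)=C/CC/C(C)=C/CC/C(C)=C/CBr
F4 | step 1 | sodium 4-methoxy-3-methylphenolate | [Na+].[O-]c1ccc(OC)c(C)c1
F5 | step 3 | 4,4-dimethoxy-3-methylcyclohexa-2,5-dien-1-one | O=C1C=CC(OC)(OC)C(C)=C1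
F6 | step 3 | lithium 4,4-dimethoxy-5-methylcyclohexa-1,5-dien-1-olate | [Li+].[O-]C1=CCC(OC)(OC)C(C)=C1
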